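**Retrosynthetic overview**

1. Atom labels: pyrrole N–C9a–C1–C2–C3; ring B C9a–C9–C10(Et)–C11(O)–C12–C1; lactone D C11–O–C14(=O)–C13(Me)–C12; azepine N–C5–C6–C7–C8–C9–C9a; lactone E C18(O)–C19–C20(Me)–C21(=O) on C3.
2. Feature: the five carbons C5–C9 bridge the pyrrole nitrogen and its α-carbon C9a, and C9 is already held beside C9a by C10–C12 of lactone D. With C7 as a carbonyl this chain is a cross-conjugated divinyl ketone, so C9a–C9 (ring B) and then N–C5 (azepine) are made by two conjugate additions in one flask, and the C7 oxygen is removed last.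
3. Dienone 33 comes from C9 aldehyde 27 (Wittig to the enal, vinyl addition, N-deprotection, oxidation); 27 comes from the all-cis lactone D, made by hydrogenating butenolide 24 on the face opposite the C11 side chain.
4. 24 is joined by Suzuki coupling of tetronate triflate 15 (C10 and C11 from an Evans glyoxylate aldol, ring from a Dieckmann condensation of a propanoate) with pyrrolylboronate 23 (C20 from a chiral bromo ester, C18 from a CBS reduction, boron placed by C–H borylation).
5. Ring order: lactone E, butenolide D, saturation of D, ring B, azepine.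

Key step: step 21

Remark: bromo ester 16 and N-Boc acid 17 are taken as purchasable; the C7 carbinol of 31 and 32 is an epimer mixture that converges on oxidation in step 20.

**Route**

Step 1
Reactants: 1 (S)-4-benzyloxazolidin-2-one; 2 butanoyl chloride
Product: 3 (S)-4-benzyl-3-butanoyloxazolidin-2-one
Conditions: n-BuLi, THF, −78 °C; then 2, −78 → 0 °C
Reagents that add atoms: none
Why: N-acylation of the lithiated oxazolidinone by an acid chloride, with no new stereocentre.

Step 2
Reactants: 3 (S)-4-benzyl-3-butanoyloxazolidin-2-one; 4 ethyl glyoxylate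
Product: 6 ethyl (2S,3S)-3-{[(4S)-4-benzyl-2-oxo-1,3-oxazolidin-3-yl]carbonyl}-2-hydroxypentanoate, via boron enolate 5 (not isolated)
Conditions: Bu2BOTf, iPr2NEt, CH2Cl2, 0 °C; then 4 (freshly cracked), −78 → 0 °C; H2O2, pH 7 buffer, MeOH
Reagents that add atoms: none
Why: Evans syn aldol reaction, in which the (Z)-boron enolate reacts through a Zimmerman–Traxler chair on the face away from the benzyl group and so sets C10 and C11 together (syn, both S in 6).

Step 3
Reactants: 6 aldol adduct
Product: 7 (2S,3S)-2-ethyl-3-hydroxybutanedioic acid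
Conditions: LiOH, H2O2, THF/H2O, 0 °C → rt; Na2SO3; HCl
Reagents that add atoms: hydrogen peroxide (OO); lithium hydroxide ([Li+].[OH-])
Why: Hydroperoxide cleaves the exocyclic imide carbonyl and hydroxide saponifies the ethyl ester, and the hydroxy carboxylates formed do not epimerise.

Step 4
Reactants: 7 diacid
Product: 8 (2S)-2-[(4S)-2,2-dimethyl-5-oxo-1,3-dioxolan-4-yl]butanoic acid
Conditions: 2,2-dimethoxypropane, TsOH (cat.), rt
Reagents that add atoms: 2,2-dimethoxypropane (COC(C)(C)OC)
Why: Acetonide formation takes up the α-hydroxy acid as the five-membered dioxolanone in preference to the six-membered alternative, which differentiates the C12 carboxyl from the free C9 carboxyl.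

Step 5
Reactants: 8 dioxolanone acid
Product: 9 (5S)-5-[(2R)-1-hydroxybutan-2-yl]-2,2-dimethyl-1,3-dioxolan-4-one
Conditions: BH3·THF, THF, 0 °C → rt; MeOH quench
Reagents that add atoms: none
Why: Borane reduces a free carboxylic acid through its acyloxyborane much faster than the dioxolanone ester, and the acid-free work-up avoids translactonisation.

Step 6
Reactants: 9 primary alcohol
Product: 10 (5S)-5-[(2R)-1-{[tert-butyl(dimethyl)silyl]oxy}butan-2-yl]-2,2-dimethyl-1,3-dioxolan-4-one
Conditions: TBSCl, imidazole, CH2Cl2, 0 °C → rt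
Reagents that add atoms: tert-butyldimethylsilyl chloride (CC(C)(C)[Si](C)(C)Cl)
Why: Routine silylation of a primary alcohol, which keeps the C9 oxygen from lactonising onto C12 later.

Step 7
Reactants: 10 silyl ether; 11 propanoyl chloride
Product: 13 methyl (2S,3R)-3-({[tert-butyl(dimethyl)silyl]oxy}methyl)-2-(propanoyloxy)pentanoate, via hydroxy ester 12 (not isolated)
Conditions: K2CO3 (cat.), MeOH, 0 °C → rt; evaporate; then 11, pyridine, DMAP (cat.), CH2Cl2, 0 °C
Reagents that add atoms: methanol (CO)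
Why: Methoxide transesterification opens the dioxolanone with loss of acetone, and the freed secondary alcohol is then acylated; C11 is untouched.

Step 8
Reactants: 13 propanoate
Product: 14 (5S)-5-[(2R)-1-{[tert-butyl(dimethyl)silyl]oxy}butan-2-yl]-4-hydroxy-3-methylfuran-2(5H)-one
Conditions: LiHMDS (2.5 equiv), THF, −78 °C → rt; cold 1 M HCl
Reagents that add atoms: none
Why: Dieckmann condensation in which the propanoate enolate attacks the methyl ester (5-exo-trig) and formation of the tetronate anion drives the reaction and protects C11 from epimerisation.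

Step 9
Reactants: 14 tetronic acid
Product: 15 (2S)-2-[(2R)-1-{[tert-butyl(dimethyl)silyl]oxy}butan-2-yl]-4-methyl-5-oxo-2,5-dihydrofuran-3-yl trifluoromethanesulfonate
Conditions: Tf2O, iPr2NEt, CH2Cl2, −78 °C
Reagents that add atoms: trifluoromethanesulfonic anhydride (O=S(=O)(OS(=O)(=O)C(F)(F)F)C(F)(F)F)
Why: O-sulfonylation of the vinylogous acid gives an electron-poor vinyl triflate ready for cross-coupling.

Step 10
Reactants: 16 methyl (R)-3-bromo-2-methylpropanoate; 17 1-(tert-butoxycarbonyl)pyrrole-2-carboxylic acid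
Product: 20 methyl (2S)-4-[1-(tert-butoxycarbonyl)pyrrol-2-yl]-2-methyl-4-oxobutanoate, via organozinc bromide 18 (not isolated), via acid chloride 19 (not isolated)
Conditions: 16, Zn, I2 (cat.), DMA, 70 °C; 17, 1-chloro-N,N,2-trimethylprop-1-en-1-amine, CH2Cl2, 0 °C; combine, Pd(PPh3)4 (5 mol%), THF, rt
Reagents that add atoms: none
Why: Negishi acylation of a β-zincio ester with an acid chloride, which fixes the ketone at the CH2 end without ambiguity and leaves the C20 stereocentre (β to zinc, not enolised) intact.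

Step 11
Reactants: 20 keto ester
Product: 22 tert-butyl 2-[(2S,4S)-4-methyl-5-oxooxolan-2-yl]pyrrole-1-carboxylate, via hydroxy ester 21 (not isolated)
Conditions: (R)-2-methyl-CBS-oxazaborolidine (15 mol%), BH3·SMe2, THF, −20 °C; MeOH; then PPTS (cat.), PhMe, 50 °C
Reagents that add atoms: none
Why: Corey–Bakshi–Shibata reduction with the N-Boc-pyrrolyl group as the large substituent should give the 18S alcohol by catalyst control (by analogy with aryl alkyl ketones), and the γ-hydroxy ester closes to the cis lactone.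

Step 12
Reactants: 22 pyrrolyl lactone
Product: 23 tert-butyl 2-[(2S,4S)-4-methyl-5-oxooxolan-2-yl]-4-(4,4,5,5-tetramethyl-1,3,2-dioxaborolan-2-yl)pyrrole-1-carboxylate
Conditions: [Ir(OMe)(cod)]2 (1.5 mol%), dtbpy (3 mol%), B2pin2, THF, 60 °C
Reagents that add atoms: bis(pinacolato)diboron (CC1(C)OB(OC1(C)C)B1OC(C)(C)C(C)(C)O1)
Why: Iridium-catalysed C–H borylation is governed by sterics, and C4 is the only ring C–H not flanked by the N-Boc group or the C2 substituent.

Step 13
Reactants: 15 tetronate triflate; 23 pyrrolylboronate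
Product: 24 tert-butyl 4-[(2S)-2-[(2R)-1-{[tert-butyl(dimethyl)silyl]oxy}butan-2-yl]-4-methyl-5-oxo-2,5-dihydrofuran-3-yl]-2-[(2S,4S)-4-methyl-5-oxooxolan-2-yl]pyrrole-1-carboxylate
Conditions: PdCl2(dppf) (5 mol%), Na2CO3 (aq.), THF, 45 °C
Reagents that add atoms: none
Why: Suzuki–Miyaura coupling of an activated vinyl triflate with a 3-pyrrolylboronate, run with a mild base so that the γ-hydrogen at C11 is not epimerised.

Step 14
Reactants: 24 butenolide
Product: 25 tert-butyl 4-[(2R,3R,4R)-2-[(2R)-1-{[tert-butyl(dimethyl)silyl]oxy}butan-2-yl]-4-methyl-5-oxooxolan-3-yl]-2-[(2S,4S)-4-methyl-5-oxooxolan-2-yl]pyrrole-1-carboxylate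
Conditions: H2 (10 bar), 10% Pd/C, EtOAc, rt
Reagents that add atoms: none
Why: Heterogeneous hydrogenation adds both hydrogens cis on the face opposite the branched C11 side chain, so that the pyrrole at C12 and the methyl at C13 end cis to that chain (all-cis lactone D).

Step 15
Reactants: 25 silyl ether
Product: 26 tert-butyl 4-[(2R,3R,4R)-2-[(2R)-1-hydroxybutan-2-yl]-4-methyl-5-oxooxolan-3-yl]-2-[(2S,4S)-4-methyl-5-oxooxolan-2-yl]pyrrole-1-carboxylate
Conditions: HF·pyridine, pyridine, THF, 0 °C → rt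
Reagents that add atoms: none
Why: Buffered fluoride cleaves the primary silyl ether without base, so the epimerisable C13 and both lactones are left alone.

Step 16
Reactants: 26 primary alcohol
Product: 27 tert-butyl 4-[(2R,3R,4R)-4-methyl-5-oxo-2-[(2S)-1-oxobutan-2-yl]oxolan-3-yl]-2-[(2S,4S)-4-methyl-5-oxooxolan-2-yl]pyrrole-1-carboxylate
Conditions: DMP, CH2Cl2, 0 °C → rt; used at once
Reagents that add atoms: none
Why: Dess–Martin oxidation is neutral enough to leave the α-stereocentre C10 of the new aldehyde intact, and the N-Boc group keeps the pyrrole inert to the oxidant and to the aldehyde.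

Step 17
Reactants: 27 aldehyde; 28 (triphenylphosphoranylidene)acetaldehyde
Product: 29 tert-butyl 4-[(2S,3R,4R)-4-methyl-5-oxo-2-[(3R,4E)-6-oxohex-4-en-3-yl]oxolan-3-yl]-2-[(2S,4S)-4-methyl-5-oxooxolan-2-yl]pyrrole-1-carboxylate
Conditions: PhMe, 70 °C
Reagents that add atoms: none
Why: Wittig olefination with a stabilised, non-basic ylide gives the (E)-enal without eliminating the β-acyloxy group or epimerising C10.

Step 18
Reactants: 29 enal; 30 vinyl bromide
Product: 31 tert-butyl 4-[(2S,3R,4R)-2-[(3R,4E)-6-hydroxyocta-4,7-dien-3-yl]-4-methyl-5-oxooxolan-3-yl]-2-[(2S,4S)-4-methyl-5-oxooxolan-2-yl]pyrrole-1-carboxylate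
Conditions: CrCl2, NiCl2 (2 mol%), DMF, rt
Reagents that add atoms: none
Why: Nozaki–Hiyama–Kishi vinylation adds 1,2 to the aldehyde only, sparing both lactones and the carbamate.

Step 19
Reactants: 31 N-Boc dienol
Product: 32 (3S,5S)-5-{4-[(2S,3R,4R)-2-[(3R,4E)-6-hydroxyocta-4,7-dien-3-yl]-4-methyl-5-oxooxolan-3-yl]-1H-pyrrol-2-yl}-3-methyloxolan-2-one
Conditions: o-dichlorobenzene (degassed), 170 °C, 30 min
Reagents that add atoms: none
Why: Thermal fragmentation of a pyrrole N-Boc group to isobutene and CO2 needs no acid or base, and it is done here because the molecule holds no Michael acceptor for the freed pyrrole to attack.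

Step 20
Reactants: 32 N–H dienol
Product: 33 (3S,5S)-3-methyl-5-{4-[(2S,3R,4R)-4-methyl-5-oxo-2-[(3R,4E)-6-oxoocta-4,7-dien-3-yl]oxolan-3-yl]-1H-pyrrol-2-yl}oxolan-2-one
Conditions: MnO2, CH2Cl2, 0 °C → rt; filter; used at once
Reagents that add atoms: none
Why: MnO2 oxidises the doubly allylic alcohol to the divinyl ketone under neutral conditions that an N–H pyrrole tolerates.

Step 21
Reactants: 33 dienone
Product: 35 7-oxo derivative of the target, via vinyl ketone 34 (not isolated)
Conditions: Sc(OTf)3 (20 mol%), MeCN (0.005 M), 0 °C → rt; then DBU, rt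
Reagents that add atoms: none
Why: Sc(OTf)3 binds the dienone carbonyl and the free pyrrole α-carbon (C9a) adds to the β-carbon C9 of the substituted enone arm, rearomatisation then giving vinyl ketone 34; DBU next makes the N–H nucleophilic enough to add to the terminal carbon C5. Both events are known reaction types, the Lewis-acid Friedel–Crafts conjugate addition of pyrroles to enones and the base-mediated aza-Michael addition of a pyrrole N–H to a vinyl ketone, and only their use back to back on the two arms of one dienone is untried. Ring B closes 6-exo-trig (C9a–C9) and the azepine closes 7-endo-trig (N–C5). The one new stereocentre, C9, is set in a chair-like transition state that keeps the C10 ethyl group and the C11 oxygen equatorial and the enone arm pseudo-equatorial, so C8 ends trans to the ethyl group (9R), and because the carbon addition can revert under the Lewis acid this diequatorial isomer should also be favoured at equilibrium. Site selectivity is needed twice: the α-carbon must win over the β-carbon C2, which can also reach C9 through a six-membered array but is less nucleophilic and is flanked by both lactone-bearing substituents, and C9 must be attacked and not C5, which the α-carbon cannot reach in a small ring. High dilution suppresses reaction of the exposed vinyl ketone between molecules, and nitrogen comes within reach of C5 only after ring B has formed.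

Step 22
Reactants: 35 ketone
Product: 36 C7 4-methylbenzenesulfonylhydrazone of 35
Conditions: TsNHNH2, MgSO4, THF, 45 °C
Reagents that add atoms: 4-methylbenzenesulfonohydrazide (Cc1ccc(cc1)S(=O)(=O)NN)
Why: Hydrazone condensation at the only ketone, under aprotic and near-neutral conditions that avoid solvolysis of the pyrrolylic lactone E.

Step 23
Reactants: 36 tosylhydrazone
Product: 39 CNP0232452.6 (target), via N-boryl tosylhydrazine 37 (not isolated), via alkyldiazene 38 (not isolated)
Conditions: catecholborane, CHCl3, 0 °C → rt; then NaOAc·3H2O, reflux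
Reagents that add atoms: none
Why: Catecholborane reduction of a tosylhydrazone (a mild variant of the Caglioti reduction): hydride adds to C7, acetate triggers loss of sulfinate, and the diazene loses N2 to leave CH2 without strong acid or base, so C13 and both lactones survive.

**Compound list**

1 | (S)-4-benzyloxazolidin-2-one | O=C1N[C@@H](Cc2ccccc2)CO1 | starting material
2 | butanoyl chloride | CCCC(=O)Cl | starting material
3 | (S)-4-benzyl-3-butanoyloxazolidin-2-one | CCCC(=O)N1[C@@H](Cc2ccccc2)COC1=O | intermediate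
4 | ethyl glyoxylate | CCOC(=O)C=O | starting material
5 | (Z)-dibutylboron enolate of 3 | CC/C=C(\OB(CCCC)CCCC)N1[C@@H](Cc2ccccc2)COC1=O | intermediate
6 | ethyl (2S,3S)-3-{[(4S)-4-benzyl-2-oxo-1,3-oxazolidin-3-yl]carbonyl}-2-hydroxypentanoate | CC[C@H](C(=O)N1[C@@H](Cc2ccccc2)COC1=O)[C@H](O)C(=O)OCC | intermediate
7 | (2S,3S)-2-ethyl-3-hydroxybutanedioic acid | CC[C@H](C(=O)O)[C@H](O)C(=O)O | intermediate
8 | (2S)-2-[(4S)-2,2-dimethyl-5-oxo-1,3-dioxolan-4-yl]butanoic acid | CC[C@H](C(=O)O)[C@@H]1OC(C)(C)OC1=O | intermediate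
9 | (5S)-5-[(2R)-1-hydroxybutan-2-yl]-2,2-dimethyl-1,3-dioxolan-4-one | CC[C@H](CO)[C@@H]1OC(C)(C)OC1=O | intermediate
10 | (5S)-5-[(2R)-1-{[tert-butyl(dimethyl)silyl]oxy}butan-2-yl]-2,2-dimethyl-1,3-dioxolan-4-one | CC[C@H](CO[Si](C)(C)C(C)(C)C)[C@@H]1OC(C)(C)OC1=O | intermediate
11 | propanoyl chloride | CCC(=O)Cl | starting material
12 | methyl (2S,3R)-3-({[tert-butyl(dimethyl)silyl]oxy}methyl)-2-hydroxypentanoate | CC[C@H](CO[Si](C)(C)C(C)(C)C)[C@H](O)C(=O)OC | intermediate
13 | methyl (2S,3R)-3-({[tert-butyl(dimethyl)silyl]oxy}methyl)-2-(propanoyloxy)pentanoate | CC[C@H](CO[Si](C)(C)C(C)(C)C)[C@H](OC(=O)CC)C(=O)OC | intermediate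
14 | (5S)-5-[(2R)-1-{[tert-butyl(dimethyl)silyl]oxy}butan-2-yl]-4-hydroxy-3-methylfuran-2(5H)-one | CC[C@H](CO[Si](C)(C)C(C)(C)C)[C@@H]1OC(=O)C(C)=C1O | intermediate
15 | (2S)-2-[(2R)-1-{[tert-butyl(dimethyl)silyl]oxy}butan-2-yl]-4-methyl-5-oxo-2,5-dihydrofuran-3-yl trifluoromethanesulfonate | CC[C@H](CO[Si](C)(C)C(C)(C)C)[C@@H]1OC(=O)C(C)=C1OS(=O)(=O)C(F)(F)F | intermediate
16 | methyl (R)-3-bromo-2-methylpropanoate | BrC[C@H](C)C(=O)OC | starting material
17 | 1-(tert-butoxycarbonyl)pyrrole-2-carboxylic acid | CC(C)(C)OC(=O)n1cccc1C(=O)O | starting material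
18 | [(2R)-3-methoxy-2-methyl-3-oxopropyl]zinc bromide | Br[Zn]C[C@H](C)C(=O)OC | intermediate
19 | tert-butyl 2-(chlorocarbonyl)pyrrole-1-carboxylate | CC(C)(C)OC(=O)n1cccc1C(=O)Cl | intermediate
20 | methyl (2S)-4-[1-(tert-butoxycarbonyl)pyrrol-2-yl]-2-methyl-4-oxobutanoate | CC(C)(C)OC(=O)n1cccc1C(=O)C[C@H](C)C(=O)OC | intermediate
21 | methyl (2S,4S)-4-[1-(tert-butoxycarbonyl)pyrrol-2-yl]-4-hydroxy-2-methylbutanoate | CC(C)(C)OC(=O)n1cccc1[C@@H](O)C[C@H](C)C(=O)OC | intermediate
22 | tert-butyl 2-[(2S,4S)-4-methyl-5-oxooxolan-2-yl]pyrrole-1-carboxylate (cis lactone E) | CC(C)(C)OC(=O)n1cccc1[C@@H]1C[C@H](C)C(=O)O1 | intermediate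
23 | tert-butyl 2-[(2S,4S)-4-methyl-5-oxooxolan-2-yl]-4-(4,4,5,5-tetramethyl-1,3,2-dioxaborolan-2-yl)pyrrole-1-carboxylate | CC(C)(C)OC(=O)n1cc(B2OC(C)(C)C(C)(C)O2)cc1[C@@H]1C[C@H](C)C(=O)O1 | intermediate
24 | butenolide: N-Boc pyrrole with lactone E at C3 and the 3-methyl-5-substituted butenolide at C1, C9 as CH2OTBS (10R,11S,18S,20S) | CC[C@H](CO[Si](C)(C)C(C)(C)C)[C@@H]1OC(=O)C(C)=C1c1cn(C(=O)OC(C)(C)C)c(c1)[C@@H]1C[C@H](C)C(=O)O1 | intermediate
25 | all-cis lactone D, C9 as CH2OTBS, N-Boc (10R,11R,12R,13R,18S,20S) | CC[C@H](CO[Si](C)(C)C(C)(C)C)[C@@H]1OC(=O)[C@H](C)[C@@H]1c1cn(C(=O)OC(C)(C)C)c(c1)[C@@H]1C[C@H](C)C(=O)O1 | intermediate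
26 | all-cis lactone D, C9 as CH2OH, N-Boc (10R,11R,12R,13R,18S,20S) | CC[C@H](CO)[C@@H]1OC(=O)[C@H](C)[C@@H]1c1cn(C(=O)OC(C)(C)C)c(c1)[C@@H]1C[C@H](C)C(=O)O1 | intermediate
27 | C9 aldehyde, N-Boc (10S,11R,12R,13R,18S,20S) | CC[C@H](C=O)[C@@H]1OC(=O)[C@H](C)[C@@H]1c1cn(C(=O)OC(C)(C)C)c(c1)[C@@H]1C[C@H](C)C(=O)O1 | intermediate
28 | (triphenylphosphoranylidene)acetaldehyde | O=CC=P(c1ccccc1)(c1ccccc1)c1ccccc1 | starting material
29 | (E)-enal C9=C8–C7HO, N-Boc (10R,11S,12R,13R,18S,20S) | CC[C@H](/C=C/C=O)[C@@H]1OC(=O)[C@H](C)[C@@H]1c1cn(C(=O)OC(C)(C)C)c(c1)[C@@H]1C[C@H](C)C(=O)O1 | intermediate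
30 | vinyl bromide | C=CBr | starting material
31 | N-Boc dienol, C7 carbinol as epimer mixture (10R,11S,12R,13R,18S,20S) | CC[C@H](/C=C/C(O)C=C)[C@@H]1OC(=O)[C@H](C)[C@@H]1c1cn(C(=O)OC(C)(C)C)c(c1)[C@@H]1C[C@H](C)C(=O)O1 | intermediate
32 | N–H dienol, C7 carbinol as epimer mixture | CC[C@H](/C=C/C(O)C=C)[C@@H]1OC(=O)[C@H](C)[C@@H]1c1c[nH]c(c1)[C@@H]1C[C@H](C)C(=O)O1 | intermediate
33 | N–H pyrrole divinyl ketone, key-step precursor (10R,11S,12R,13R,18S,20S) | CC[C@H](/C=C/C(=O)C=C)[C@@H]1OC(=O)[C@H](C)[C@@H]1c1c[nH]c(c1)[C@@H]1C[C@H](C)C(=O)O1 | intermediate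
34 | vinyl ketone with ring B closed and N–H free (9R,10R,11S,12R,13R,18S,20S) | CC[C@H]1[C@@H]2OC(=O)[C@H](C)[C@@H]2c2cc([C@@H]3C[C@H](C)C(=O)O3)[nH]c2[C@@H]1CC(=O)C=C | intermediate
35 | 7-oxo derivative of the target | CC[C@H]1[C@@H]2OC(=O)[C@H](C)[C@@H]2c2cc([C@@H]3C[C@H](C)C(=O)O3)n3c2[C@@H]1CC(=O)CC3 | intermediate
36 | C7 4-methylbenzenesulfonylhydrazone of 35 (C=N isomers) | CC[C@H]1[C@@H]2OC(=O)[C@H](C)[C@@H]2c2cc([C@@H]3C[C@H](C)C(=O)O3)n3c2[C@@H]1CC(=NNS(=O)(=O)c1ccc(C)cc1)CC3 | intermediate
37 | N-(1,3,2-benzodioxaborol-2-yl) tosylhydrazine at C7 | CC[C@H]1[C@@H]2OC(=O)[C@H](C)[C@@H]2c2cc([C@@H]3C[C@H](C)C(=O)O3)n3c2[C@@H]1CC(N(NS(=O)(=O)c1ccc(C)cc1)B1Oc2ccccc2O1)CC3 | intermediate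
38 | C7 alkyldiazene | CC[C@H]1[C@@H]2OC(=O)[C@H](C)[C@@H]2c2cc([C@@H]3C[C@H](C)C(=O)O3)n3c2[C@@H]1CC(N=N)CC3 | intermediate
39 | CNP0232452.6 (9R,10R,11S,12R,13R,18S,20S) | CC[C@H]1[C@@H]2OC(=O)[C@H](C)[C@@H]2c2cc([C@@H]3C[C@H](C)C(=O)O3)n3c2[C@@H]1CCCC3 | target

**Step count**

Total: 23 steps. Longest linear sequence: 20 steps (steps 1–9, then 13–23).

**Steps most likely to fail**

Step 21. The exposed vinyl ketone arm may oligomerise by intermolecular addition before ring B has closed, the flanked β-carbon may compete, the Lewis acid may ionise the pyrrolylic C18–O bond of lactone E and scramble C18, or the nitrogen addition may stall with so weakly acidic a pyrrole. The fallback never exposes the terminal vinyl ketone until ring B exists. It sets out from aldehyde 27. A mono-Horner–Wadsworth–Emmons reaction with tetraethyl (2-oxopropane-1,3-diyl)bis(phosphonate) (LiCl, iPr2NEt) should give the enone β-ketophosphonate F1. Thermolysis of the carbamate should give the N–H pyrrole F2. Sc(OTf)3, which can now chelate the β-ketophosphonate, should close ring B on the single enone arm to give the ring-B ketophosphonate F3. A second Horner–Wadsworth–Emmons reaction with aqueous formaldehyde and K2CO3 should then generate vinyl ketone 34 in dilute solution, where the same base lets the nitrogen add, and the route is rejoined at 35.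

Step 14. Slow hydrogen uptake at the hindered tetrasubstituted alkene may call for conditions under which the pyrrolylic C–O bond of lactone E is hydrogenolysed or the pyrrole ring is saturated, and desorption and readsorption may erode the all-cis outcome. The fallback replaces surface hydrogenation by conjugate reduction and kinetic protonation. It sets out from 24. Copper hydride ([(Ph3P)CuH]6 cat., PhMe2SiH) should deliver hydride to C12 on the face away from the C11 side chain and give the silyl ketene acetal F4. Protonation with 2,6-di-tert-butylphenol at −78 °C should occur on the face away from both neighbours and place the C13 methyl cis, rejoining at 25.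

Step 19. At 170 °C the doubly allylic alcohol may ionise or dehydrate once the electron-rich pyrrole is set free, or the pyrrolylic lactone may open. The fallback oxidises before deprotecting. It sets out from 31. Dess–Martin periodinane should give the N-Boc dienone F5, which is stable because the carbamate keeps the pyrrole unreactive. Brief heating in hexafluoroisopropanol, a medium known both to cleave pyrrole N-Boc groups and to promote Friedel–Crafts conjugate addition to enones, should release the pyrrole in the presence of its acceptor and lead on to 34. DBU then closes the azepine, rejoining at 35.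

**Further compounds**

F1 | step 21 | N-Boc enone β-ketophosphonate, C9=C8–C7(=O)–CH2P(O)(OEt)2 arm | CC[C@H](/C=C/C(=O)CP(=O)(OCC)OCC)[C@@H]1OC(=O)[C@H](C)[C@@H]1c1cn(C(=O)OC(C)(C)C)c(c1)[C@@H]1C[C@H](C)C(=O)O1
F2 | step 21 | N–H enone β-ketophosphonate | CC[C@H](/C=C/C(=O)CP(=O)(OCC)OCC)[C@@H]1OC(=O)[C@H](C)[C@@H]1c1c[nH]c(c1)[C@@H]1C[C@H](C)C(=O)O1
F3 | step 21 | ring-B ketophosphonate | CC[C@H]1[C@@H]2OC(=O)[C@H](C)[C@@H]2c2cc([C@@H]3C[C@H](C)C(=O)O3)[nH]c2[C@@H]1CC(=O)CP(=O)(OCC)OCC
F4 | step 14 | dimethyl(phenyl)silyl ketene acetal of lactone D with C12 reduced | CC[C@H](CO[Si](C)(C)C(C)(C)C)[C@@H]1OC(O[Si](C)(C)c2ccccc2)=C(C)[C@@H]1c1cn(C(=O)OC(C)(C)C)c(c1)[C@@H]1C[C@H](C)C(=O)O1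
F5 | step 19 | N-Boc divinyl ketone | CC[C@H](/C=C/C(=O)C=C)[C@@H]1OC(=O)[C@H](C)[C@@H]1c1cn(C(=O)OC(C)(C)C)c(c1)[C@@H]1C[C@H](C)C(=O)O1
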